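**Overview**

1. Retrosynthetic cuts, in order: the prenyl C–C bond at C2' of ring B (aromatic Claisen from the 3'-O-(1,1-dimethylallyl) ether); C4–C4a of ring C (B-alkyl Suzuki–Miyaura); O1–C2 (iridium-catalysed allylic etherification, separating ring A from ring B); ring D (propargyl Claisen on 3,4-dihydroxybenzaldehyde).
2. Forward: ring D is closed first on the ring B aldehyde, which is extended to an (E)-cinnamyl methyl carbonate. Ring A (from 4-bromoresorcinol) is joined through O1–C2, ring C is closed at C4–C4a, and the prenyl group goes on last.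
3. Enabling feature: C2, the only stereocentre, is a benzylic ether carbon bound to O1, to C1' of ring B and to C3. It therefore maps onto a branched aryl allyl ether whose vinyl group becomes C3–C4 and whose ortho bromine on ring A marks C4a.
4. Stereochemistry: C2 is set as (R) by the chiral phosphoramidite on iridium; no later step breaks a bond at C2 and no later step uses strong acid.

Key step: step 8

Assumption: the (Ra,Rc,Rc) ligand is taken to give the (R) ether, following the sense of induction usual for cinnamyl carbonates with heteroatom nucleophiles; if the sense is opposite for this pair, the (Sa,Sc,Sc) ligand is used with no other change.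

**Route**

Step 1
Reactants: 1 3,4-dihydroxybenzaldehyde; 2 3-chloro-3-methylbut-1-yne
Product: 3 3-hydroxy-4-[(2-methylbut-3-yn-2-yl)oxy]benzaldehyde
Conditions: 2 (1.1 equiv), CuCl2 (0.5 mol%), DBU (1.05 equiv), MeCN, argon, 0 °C
Reagents that add atoms: none
Why: With one equivalent of base only the more acidic 4-hydroxyl (para to the formyl group) is ionised, and this phenoxide is alkylated by the copper-activated tertiary propargylic chloride (copper-catalysed O-propargylation of a phenol), leaving the 3-hydroxyl free.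

Step 2
Reactants: 3 3-hydroxy-4-[(2-methylbut-3-yn-2-yl)oxy]benzaldehyde
Product: 4 3-[(tert-butyldimethylsilyl)oxy]-4-[(2-methylbut-3-yn-2-yl)oxy]benzaldehyde
Conditions: TBSCl, imidazole, DMF, 0 °C to rt
Reagents that add atoms: tert-butyldimethylsilyl chloride, CC(C)(C)[Si](C)(C)Cl
Why: Imidazole-promoted silylation of a phenol is routine and masks the 3-hydroxyl so that it cannot act as a nucleophile during the rearrangement or in the later allylic substitution.

Step 3
Reactants: 4 3-[(tert-butyldimethylsilyl)oxy]-4-[(2-methylbut-3-yn-2-yl)oxy]benzaldehyde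
Product: 5 8-[(tert-butyldimethylsilyl)oxy]-2,2-dimethyl-2H-chromene-6-carbaldehyde
Conditions: PhNEt2, 180 °C
Reagents that add atoms: none
Why: The thermal aryl propargyl ether Claisen rearrangement can only go to C5 of the benzaldehyde (the other ortho carbon carries the silyloxy group), and the usual hydrogen shift and oxa-6π electrocyclisation then close ring D as the 2,2-dimethyl-2H-chromene.

Step 4
Reactants: 5 8-[(tert-butyldimethylsilyl)oxy]-2,2-dimethyl-2H-chromene-6-carbaldehyde
Product: 6 ethyl (E)-3-{8-[(tert-butyldimethylsilyl)oxy]-2,2-dimethyl-2H-chromen-6-yl}prop-2-enoate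
Conditions: (EtO)2P(O)CH2CO2Et, NaH, THF, 0 °C to rt
Reagents that add atoms: triethyl phosphonoacetate, CCOC(=O)CP(=O)(OCC)OCC
Why: Horner–Wadsworth–Emmons olefination of an aromatic aldehyde with a stabilised phosphonate gives the (E)-enoate reliably, and the anhydrous conditions spare the aryl silyl ether.

Step 5
Reactants: 6 ethyl (E)-3-{8-[(tert-butyldimethylsilyl)oxy]-2,2-dimethyl-2H-chromen-6-yl}prop-2-enoate
Product: 7 (E)-3-{8-[(tert-butyldimethylsilyl)oxy]-2,2-dimethyl-2H-chromen-6-yl}prop-2-en-1-ol
Conditions: i-Bu2AlH (2.5 equiv), CH2Cl2, −78 °C to 0 °C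
Reagents that add atoms: none
Why: Low-temperature 1,2-reduction of an enoate with i-Bu2AlH gives the allylic alcohol without touching the alkene geometry, the ring D alkene or the silyl ether.

Step 6
Reactants: 7 (E)-3-{8-[(tert-butyldimethylsilyl)oxy]-2,2-dimethyl-2H-chromen-6-yl}prop-2-en-1-ol
Product: 8 (E)-3-{8-[(tert-butyldimethylsilyl)oxy]-2,2-dimethyl-2H-chromen-6-yl}prop-2-en-1-yl methyl carbonate
Conditions: ClCO2Me, pyridine, CH2Cl2, 0 °C; purification on Et3N-deactivated silica
Reagents that add atoms: methyl chloroformate, COC(=O)Cl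
Why: Acylation of a primary allylic alcohol with a chloroformate is standard and installs the leaving group that iridium ionises in step 8.

Step 7
Reactants: 9 4-bromobenzene-1,3-diol (4-bromoresorcinol)
Product: 10 2-bromo-5-[(triisopropylsilyl)oxy]phenol
Conditions: TIPSCl (1.0 equiv), imidazole, CH2Cl2, −20 °C to 0 °C
Reagents that add atoms: triisopropylsilyl chloride, CC(C)[Si](Cl)(C(C)C)C(C)C
Why: In this sterically governed silylation the bulky silyl chloride should take the hydroxyl para to bromine, which is unhindered, and leave the hydroxyl ortho to bromine free as the future O1.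

Step 8
Reactants: 8 (E)-3-{8-[(tert-butyldimethylsilyl)oxy]-2,2-dimethyl-2H-chromen-6-yl}prop-2-en-1-yl methyl carbonate; 10 2-bromo-5-[(triisopropylsilyl)oxy]phenol
Product: 12 (R)-6-{1-[2-bromo-5-(triisopropylsilyloxy)phenoxy]prop-2-en-1-yl}-8-(tert-butyldimethylsilyloxy)-2,2-dimethyl-2H-chromene, via lithium phenoxide 11 (not isolated)
Conditions: 10 (1.5 equiv), LiN(SiMe3)2 (1.5 equiv), THF, 0 °C; then 8, [Ir(cod)Cl]2 (2 mol%), (Ra,Rc,Rc)-O,O'-(1,1'-binaphthyl-2,2'-diyl) N,N-bis(1-phenylethyl)phosphoramidite (4 mol%, catalyst pre-activated with n-PrNH2), THF, rt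
Reagents that add atoms: none
Why: The cyclometalated monovalent iridium phosphoramidite complex ionises carbonate 8, with loss of CO2 and methoxide, to an allyl complex of trivalent iridium, and phenoxide 11 attacks the aryl-bearing allyl terminus on the face away from the metal, so that O1–C2 forms and rings A and B are joined. The closest known reaction type is the iridium-catalysed enantioselective, branched-selective allylic etherification of (E)-cinnamyl methyl carbonates with lithium aryloxides. No ring closes here; the step places the vinyl group (future C3–C4) and the ortho bromine (future C4a) that step 9 joins to close ring C. The new stereocentre C2 is controlled by the catalyst alone, the chiral phosphoramidite pocket deciding which enantiotopic allyl face is open to the nucleophile. The step needs branched over linear regioselectivity, which the iridium catalyst supplies and which the ring D oxygen para to the side chain reinforces by stabilising positive charge at the benzylic terminus, and it needs an unhindered cinnamyl arene, which is secured because both carbons ortho to the side chain on ring B still carry hydrogen. Room temperature and a short reaction time keep the electron-rich branched ether from re-ionising.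

Step 9
Reactants: 12 (R)-6-{1-[2-bromo-5-(triisopropylsilyloxy)phenoxy]prop-2-en-1-yl}-8-(tert-butyldimethylsilyloxy)-2,2-dimethyl-2H-chromene
Product: 14 (R)-8-(tert-butyldimethylsilyloxy)-2,2-dimethyl-6-[7-(triisopropylsilyloxy)chroman-2-yl]-2H-chromene, via B-alkyl-9-BBN borane 13 (not isolated)
Conditions: 9-BBN (9-borabicyclo[3.3.1]nonane, 1.5 equiv), THF, 0 °C to rt, until 12 is consumed; then degassed aq K3PO4 (3 equiv), Pd(dppf)Cl2 (5 mol%), THF, 60 °C
Reagents that add atoms: none
Why: 9-BBN adds anti-Markovnikov to the monosubstituted vinyl group far faster than to the cis-disubstituted ring D alkene, and intramolecular B-alkyl Suzuki–Miyaura coupling (zerovalent palladium inserts into C–Br, takes up the alkyl group and reductively eliminates from a seven-membered palladacycle) closes six-membered ring C at C4–C4a without touching C2, boron being too far from the ether oxygen for beta-alkoxy elimination.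

Step 10
Reactants: 14 (R)-8-(tert-butyldimethylsilyloxy)-2,2-dimethyl-6-[7-(triisopropylsilyloxy)chroman-2-yl]-2H-chromene
Product: 15 (R)-2,2-dimethyl-6-[7-(triisopropylsilyloxy)chroman-2-yl]-2H-chromen-8-ol
Conditions: KHF2 (2 equiv), MeOH/THF, rt, stopped when 14 is consumed
Reagents that add atoms: none
Why: Fluoride-mediated cleavage of aryl silyl ethers is sensitive to bulk at silicon, so the tert-butyldimethylsilyl ether on ring B should be removed well before the triisopropylsilyl ether on ring A.

Step 11
Reactants: 15 (R)-2,2-dimethyl-6-[7-(triisopropylsilyloxy)chroman-2-yl]-2H-chromen-8-ol; 2 3-chloro-3-methylbut-1-yne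
Product: 16 (R)-2,2-dimethyl-8-[(2-methylbut-3-yn-2-yl)oxy]-6-[7-(triisopropylsilyloxy)chroman-2-yl]-2H-chromene
Conditions: 2 (1.5 equiv), CuCl2 (1 mol%), DBU (1.5 equiv), dry MeCN, 0 °C
Reagents that add atoms: none
Why: Copper-catalysed O-propargylation of phenols with tertiary propargylic chlorides tolerates ortho-alkoxy phenols and is run dry and cold so that the ring A silyl ether survives the amidine base.

Step 12
Reactants: 16 (R)-2,2-dimethyl-8-[(2-methylbut-3-yn-2-yl)oxy]-6-[7-(triisopropylsilyloxy)chroman-2-yl]-2H-chromene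
Product: 17 (R)-2,2-dimethyl-8-[(2-methylbut-3-en-2-yl)oxy]-6-[7-(triisopropylsilyloxy)chroman-2-yl]-2H-chromene
Conditions: H2 (1 atm), Pd/CaCO3 poisoned with Pb(OAc)2, quinoline, EtOAc, rt, stopped after one equivalent of H2
Reagents that add atoms: none
Why: Semi-hydrogenation over the lead-poisoned palladium catalyst reduces the terminal alkyne to the alkene and leaves the ring D alkene and the benzylic C2–O1 bond alone.

Step 13
Reactants: 17 (R)-2,2-dimethyl-8-[(2-methylbut-3-en-2-yl)oxy]-6-[7-(triisopropylsilyloxy)chroman-2-yl]-2H-chromene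
Product: 18 (R)-2,2-dimethyl-7-(3-methylbut-2-en-1-yl)-6-[7-(triisopropylsilyloxy)chroman-2-yl]-2H-chromen-8-ol
Conditions: PhNEt2, 140 °C
Reagents that add atoms: none
Why: In this aromatic Claisen rearrangement the 1,1-dimethylallyl group shifts with allylic inversion to C2' (chromene C7), the only ortho carbon bearing hydrogen, arriving as a prenyl group, and tautomerisation then restores the phenol.

Step 14
Reactants: 18 (R)-2,2-dimethyl-7-(3-methylbut-2-en-1-yl)-6-[7-(triisopropylsilyloxy)chroman-2-yl]-2H-chromen-8-ol
Product: 19 (R)-6-(7-hydroxychroman-2-yl)-2,2-dimethyl-7-(3-methylbut-2-en-1-yl)-2H-chromen-8-ol (CNP0175270.2)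
Conditions: Bu4NF, AcOH (1:1), THF, 0 °C to rt
Reagents that add atoms: none
Why: Acetic-acid-buffered fluoride desilylation frees the 7-hydroxyl under nearly neutral conditions that disturb neither the prenyl group, ring D nor the C2–O1 bond.

**Compound list**

1 | 3,4-dihydroxybenzaldehyde | O=Cc1ccc(O)c(O)c1 | starting material
2 | 3-chloro-3-methylbut-1-yne | CC(C)(Cl)C#C | starting material
3 | 3-hydroxy-4-[(2-methylbut-3-yn-2-yl)oxy]benzaldehyde | O=Cc1ccc(OC(C)(C)C#C)c(O)c1 | intermediate
4 | 3-[(tert-butyldimethylsilyl)oxy]-4-[(2-methylbut-3-yn-2-yl)oxy]benzaldehyde | O=Cc1ccc(OC(C)(C)C#C)c(O[Si](C)(C)C(C)(C)C)c1 | intermediate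
5 | 8-[(tert-butyldimethylsilyl)oxy]-2,2-dimethyl-2H-chromene-6-carbaldehyde | O=Cc1cc(O[Si](C)(C)C(C)(C)C)c2OC(C)(C)C=Cc2c1 | intermediate
6 | ethyl (E)-3-{8-[(tert-butyldimethylsilyl)oxy]-2,2-dimethyl-2H-chromen-6-yl}prop-2-enoate | CCOC(=O)/C=C/c1cc(O[Si](C)(C)C(C)(C)C)c2OC(C)(C)C=Cc2c1 | intermediate
7 | (E)-3-{8-[(tert-butyldimethylsilyl)oxy]-2,2-dimethyl-2H-chromen-6-yl}prop-2-en-1-ol | OC/C=C/c1cc(O[Si](C)(C)C(C)(C)C)c2OC(C)(C)C=Cc2c1 | intermediate
8 | (E)-3-{8-[(tert-butyldimethylsilyl)oxy]-2,2-dimethyl-2H-chromen-6-yl}prop-2-en-1-yl methyl carbonate | COC(=O)OC/C=C/c1cc(O[Si](C)(C)C(C)(C)C)c2OC(C)(C)C=Cc2c1 | intermediate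
9 | 4-bromobenzene-1,3-diol (4-bromoresorcinol) | Oc1ccc(Br)c(O)c1 | starting material
10 | 2-bromo-5-[(triisopropylsilyl)oxy]phenol | Oc1cc(O[Si](C(C)C)(C(C)C)C(C)C)ccc1Br | intermediate
11 | lithium 2-bromo-5-[(triisopropylsilyl)oxy]phenoxide (formed in the flask) | [Li+].[O-]c1cc(O[Si](C(C)C)(C(C)C)C(C)C)ccc1Br | intermediate
12 | (R)-6-{1-[2-bromo-5-(triisopropylsilyloxy)phenoxy]prop-2-en-1-yl}-8-(tert-butyldimethylsilyloxy)-2,2-dimethyl-2H-chromene | C=C[C@@H](Oc1cc(O[Si](C(C)C)(C(C)C)C(C)C)ccc1Br)c1cc(O[Si](C)(C)C(C)(C)C)c2OC(C)(C)C=Cc2c1 | intermediate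
13 | (R)-6-{3-(9-borabicyclo[3.3.1]nonan-9-yl)-1-[2-bromo-5-(triisopropylsilyloxy)phenoxy]propyl}-8-(tert-butyldimethylsilyloxy)-2,2-dimethyl-2H-chromene (formed in the flask) | C1CC2CCCC(C1)B2CC[C@@H](Oc1cc(O[Si](C(C)C)(C(C)C)C(C)C)ccc1Br)c1cc(O[Si](C)(C)C(C)(C)C)c2OC(C)(C)C=Cc2c1 | intermediate
14 | (R)-8-(tert-butyldimethylsilyloxy)-2,2-dimethyl-6-[7-(triisopropylsilyloxy)chroman-2-yl]-2H-chromene | CC1(C)C=Cc2cc([C@H]3CCc4ccc(O[Si](C(C)C)(C(C)C)C(C)C)cc4O3)cc(O[Si](C)(C)C(C)(C)C)c2O1 | intermediate
15 | (R)-2,2-dimethyl-6-[7-(triisopropylsilyloxy)chroman-2-yl]-2H-chromen-8-ol | CC1(C)C=Cc2cc([C@H]3CCc4ccc(O[Si](C(C)C)(C(C)C)C(C)C)cc4O3)cc(O)c2O1 | intermediate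
16 | (R)-2,2-dimethyl-8-[(2-methylbut-3-yn-2-yl)oxy]-6-[7-(triisopropylsilyloxy)chroman-2-yl]-2H-chromene | C#CC(C)(C)Oc1cc([C@H]2CCc3ccc(O[Si](C(C)C)(C(C)C)C(C)C)cc3O2)cc2C=CC(C)(C)Oc12 | intermediate
17 | (R)-2,2-dimethyl-8-[(2-methylbut-3-en-2-yl)oxy]-6-[7-(triisopropylsilyloxy)chroman-2-yl]-2H-chromene | C=CC(C)(C)Oc1cc([C@H]2CCc3ccc(O[Si](C(C)C)(C(C)C)C(C)C)cc3O2)cc2C=CC(C)(C)Oc12 | intermediate
18 | (R)-2,2-dimethyl-7-(3-methylbut-2-en-1-yl)-6-[7-(triisopropylsilyloxy)chroman-2-yl]-2H-chromen-8-ol | CC(C)=CCc1c([C@H]2CCc3ccc(O[Si](C(C)C)(C(C)C)C(C)C)cc3O2)cc2c(c1O)OC(C)(C)C=C2 | intermediate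
19 | (R)-6-(7-hydroxychroman-2-yl)-2,2-dimethyl-7-(3-methylbut-2-en-1-yl)-2H-chromen-8-ol (CNP0175270.2) | CC(C)=CCc1c([C@H]2CCc3ccc(O)cc3O2)cc2c(c1O)OC(C)(C)C=C2 | target

**Step count and risks**

Total step count: 14. Longest linear sequence: 13 steps (steps 1 to 6 and 8 to 14, from 3,4-dihydroxybenzaldehyde); the ring A branch contributes step 7.

Steps most likely to fail:

Step 8. The hindered, weakly nucleophilic ortho-bromophenoxide may react slowly, which would allow linear ether formation, incomplete enantioselectivity, or re-ionisation of the electron-rich branched ether with loss of configuration. The fallback forms O1–C2 by displacement at a preformed stereocentre; it sets out from aldehyde 5 and comes back at 12. Enantioselective addition of Zn(CH=CH2)2 to 5, in the presence of the enantiomer of 3-exo-morpholinoisoborneol that gives the (S) carbinol, should give (S)-1-{8-[(tert-butyldimethylsilyl)oxy]-2,2-dimethyl-2H-chromen-6-yl}prop-2-en-1-ol F1. Mitsunobu etherification of this alcohol with phenol 10 (PPh3, DIAD, toluene, −20 °C) should then invert the carbinol carbon and give the (R) ether 12; the low temperature and non-polar solvent are there to suppress ionisation of the benzylic alcohol.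

Step 10. The two aryl silyl ethers may not be distinguished well enough, so that the ring A triisopropylsilyl ether is lost together with the ring B silyl ether. The fallback removes both groups and re-protects selectively; it sets out from 14 and comes back at 15. Treatment of 14 with excess Bu4NF/AcOH in THF should give the diphenol (R)-6-(7-hydroxychroman-2-yl)-2,2-dimethyl-2H-chromen-8-ol F2. Silylation of F2 with TIPSCl (1.0 equiv) and imidazole in CH2Cl2 at −20 °C should take the unhindered ring A 7-hydroxyl in preference to the chromene 8-hydroxyl, which is flanked by and hydrogen-bonded to the ring D oxygen, and so give 15.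

Step 13. The only open ortho carbon (C2') lies between the oxygen-bearing carbon and the carbon carrying the flavan unit, so the sigmatropic shift may be slow and the allyl group may migrate on to the para carbon C6' or the product may cyclise on prolonged heating. The fallback makes the C2'–prenyl bond by direct ortho C-alkylation; it sets out from 15, bypasses steps 11 to 13 and comes back at 18. Deprotonation of 15 with NaH in toluene gives the sodium phenoxide of 15 F3 as a tight ion pair, and treatment with 1-bromo-3-methylbut-2-ene in toluene at rt to 40 °C should deliver the prenyl group to the ortho carbon C2' and give 18. The O-prenyl ether is the expected by-product of this known but moderately efficient ortho-alkylation of phenoxides in non-polar media.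

**Further compounds**

F1 | step 8 | (S)-1-{8-[(tert-butyldimethylsilyl)oxy]-2,2-dimethyl-2H-chromen-6-yl}prop-2-en-1-ol | C=C[C@H](O)c1cc(O[Si](C)(C)C(C)(C)C)c2OC(C)(C)C=Cc2c1
F2 | step 10 | (R)-6-(7-hydroxychroman-2-yl)-2,2-dimethyl-2H-chromen-8-ol | CC1(C)C=Cc2cc([C@H]3CCc4ccc(O)cc4O3)cc(O)c2O1
F3 | step 13 | sodium (R)-2,2-dimethyl-6-[7-(triisopropylsilyloxy)chroman-2-yl]-2H-chromen-8-olate | [Na+].[O-]c1cc([C@H]2CCc3ccc(O[Si](C(C)C)(C(C)C)C(C)C)cc3O2)cc2C=CC(C)(C)Oc12
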